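## Structural features

Labdane numbering is used throughout: ring A is C1–C5/C10, ring B is C5–C10, C17 is the exocyclic methylene on C8, C18 (methyl) and C19 (CO2Me) sit on C4, C20 is the angular methyl on C10, and C11–C16 is the side chain on C9 with the acetate on C15. The target is a decalin diester with a (3S)-5-acetoxy-3-methylpentyl chain on C9, next to the C8=C17 methylene. Read literally, the SMILES puts H-5 and C20 on the same face, so the decalin is cis-fused (4S,5S,9S,10R,13S); it is the C5 epimer of the usual trans labd-8(17)-en-19-oate pattern. Four contiguous stereocentres (C4 quaternary, C5, C10 quaternary, C9) surround the ring fusion: CO2Me, H-5, C20 and C11 lie on one face, C18, C6 and H-9 on the other, and C13 is isolated in the chain. The fragile groups are the exocyclic alkene (acid-promoted migration, hydrogenation) and the primary acetate (base, hard nucleophiles); the neopentyl methyl ester is robust. The real difficulty is the cis fusion between two quaternary carbons, because cationic or radical A-to-B polycyclisation and dissolving-metal chemistry all lead to the trans series. A second difficulty is C9, which sits beside C10 in a conformationally mobile cis-decalin where substrate control after ring closure is unreliable. The key step exploits the C17=C8–C9–C10 array of ring B: C9 is the γ-carbon of an allylsilane whose silicon sat on C17, and a nucleophile tethered at C5 can reach C10 only on the face of C6, which is exactly the cis fusion.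

## Logic of the disconnections

21 to 19 (through 20): a carbonyl is added back at C2. Only from C2 can C10 be made electrophilic by conjugation (C2=O, C1=C10) without touching C4 or C5. This exposes the enolate retron of a conjugate addition. The forward step must remove the ketone without affecting the 8(17)-alkene or either ester.

19 to 17 (key): the C9–C10 bond is cut, C8=C17 is returned to a C8=C9 alkene with silicon on C17, and the C1=C10 enone is restored. This removes ring B, both ring-fusion-dependent stereocentres (C10, C9) and the exocyclic alkene in one operation, leaving a monocyclic enone whose only ring stereocentres are C4 and C5. The forward step needs 1,4-addition, delivery on the C6 face, and a (Z)-configured silane so that C11 ends equatorial.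

17 to 16: the C8–C17 bond is cut (silylmethyl group to vinyl bromide). The silane is acid- and oxidant-sensitive, so it is installed last before the key step. The coupling must retain the alkene geometry.

16 to 15: the C1=C10 unsaturation is removed (enone back to the silyl enol ether). The ketone then stays masked during the borane chemistry, and the transient C10 centre becomes irrelevant. The forward dehydrogenation must be regiospecific; it is, because C4 is quaternary.

15 to 8 + 13: the C7–C8 sp3–sp2 bond is cut. This splits the molecule into a ring A piece and the whole side chain, giving full convergence. The forward coupling must discriminate the two bromides of 13 (trans one first).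

13 to 12 to 10 to 9: the C8=C9 bond is traced back to an aldehyde carbon and then to the trisubstituted alkene of 9. C9 and C11–C16, including the C13 stereocentre, come from the chiral pool. The only demand is that no step touches C13.

8 to 7: the C6=C7 bond is cut (terminal alkene back to aldehyde). The formyl group is what controls the cycloaddition regiochemistry. The forward olefination must not epimerise C5.

7 to 4 + 6: the C3–C4 and C5–C10 bonds are cut ([4+2]). Ring A and the C4/C5 relationship come from the alkene geometry of 4 by a stereospecific suprafacial addition; the absolute sense comes from the catalyst. The diene terminus C3 must bond to the fully substituted C4, which the formyl group on C5 enforces.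

4 to 3 to 1 + 2, and 6 to 5: the C4=C5 alkene is cut by carbonyl olefination and the silyl enol ether by O-silylation. All four precursors are commercial. The olefination must be (E)-selective.

## Other disconnections considered

Alternative 1: the biomimetic cut of C4–C5 and C9–C10 in one A-to-B polycyclisation, the plan that comes to mind first. The forward key step would be an oxidative radical bicyclisation (Mn(OAc)3/Cu(OAc)2) or a cation–olefin bicyclisation of the acyclic β-keto ester A1, giving the bicyclic 8(17)-ene keto ester A2 directly. It is the shortest conceivable plan. The concerted cationic mode adds anti across the (E)-C5=C10 alkene. The stepwise radical mode closes ring B from a C10 radical through an equatorial, chair-like attack. Both are expected to give the trans fusion with the C19 ester cis to C6, so A2 would be the C5 epimer of what is needed. C5 lies between two quaternary carbons and offers no handle for later inversion. A (Z)-C5=C10 alkene could in principle redirect only the cationic mode, which cannot tolerate an ester-bearing initiator carbon.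

Alternative 2: a Robinson annulation route that cuts C4–C5 and C1–C10 around a methylcyclohexanedione. The forward key steps would be annulation, deconjugative C4 methylation to the Δ5 enedione ester A3, and then hydrogenation of C5=C6. The C4/C10 relationship is reliable, since the methyl enters anti to C20. The C5 hydrogen, however, must be delivered to the β face, syn to both C20 and the C19 ester and against the intrinsic α preference of such alkenes. That would rest on an ester-directed iridium hydrogenation ([Ir(cod)(PCy3)(py)]PF6) at a neopentyl trisubstituted alkene. C9 and C8 would then need about six further steps from the C9 ketone, with C9–H set on a flexible cis-decalin. The plan is longer and leaves the hardest centre to a directed reduction.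

Alternative 3: an anionic double Michael ([4+2]) annulation that cuts C4–C5 and C1–C10. The forward key step would add the α-methyl Nazarov reagent A4 to a 2-methylcycloalkenone ring B partner to give the cis-fused diketo ester A5. The cis fusion is assured, but three points argue against it. First, the C4 configuration arises from a reversible, stepwise Michael pair, and the sense (ester syn or anti to C20) cannot be predicted with confidence. Second, an unactivated α-methyl enone should be a poorer acceptor than A4 is toward itself. Third, C9 arrives as a ketone beside a second ketone at C3, so differentiation and about five steps are needed to reach the chain and the methylene, again with C9–H set by substrate control. The chosen plan sets C4/C5 by a stereospecific cycloaddition and C9/C10 together in one ring-forming transition state.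

Key step: step 12

Assumption 1: the SMILES is taken literally, so the route is designed for the cis-fused (4S,5S,9S,10R,13S) isomer and not for the trans-fused natural series.

Assumption 2: the oxazaborolidinium catalyst of step 4 is taken as whichever enantiomer delivers the (1S,2S,3S) adduct 7.

## Steps

Step 1
Reactants: 1 2,2-dimethoxyacetaldehyde; 2 methyl 2-(triphenyl-λ5-phosphanylidene)propanoate
Product: 3 methyl (2E)-4,4-dimethoxy-2-methylbut-2-enoate
Conditions: CH2Cl2, 0 °C → rt
Reagents that add atoms: none
Why: Wittig olefination with an α-methyl stabilised ylide; reversible oxaphosphetane formation should give the (E)-trisubstituted enoate, with the acetal masking the second aldehyde of glyoxal.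

Step 2
Reactants: 3 methyl (2E)-4,4-dimethoxy-2-methylbut-2-enoate
Product: 4 methyl (2E)-2-methyl-4-oxobut-2-enoate
Conditions: 1 M aq. HCl, THF, rt
Reagents that add atoms: water O
Why: Acid-catalysed acetal hydrolysis; the (E)-geometry (CHO trans to CO2Me) is the thermodynamic one and should be retained.

Step 3
Reactants: 5 (3E)-pent-3-en-2-one
Product: 6 tert-butyl(dimethyl){[(3E)-penta-1,3-dien-2-yl]oxy}silane
Conditions: t-BuMe2SiOTf, Et3N, CH2Cl2, 0 °C
Reagents that add atoms: tert-butyldimethylsilyl trifluoromethanesulfonate CC(C)(C)[Si](C)(C)OS(=O)(=O)C(F)(F)F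
Why: Soft enolisation and O-silylation on the CH3 side of the methyl ketone gives the 2-silyloxydiene; the (E)-propenyl geometry is carried over, so the terminal methyl is an outside substituent.

Step 4
Reactants: 4 methyl (2E)-2-methyl-4-oxobut-2-enoate; 6 tert-butyl(dimethyl){[(3E)-penta-1,3-dien-2-yl]oxy}silane
Product: 7 methyl (1S,2S,3S)-5-[(tert-butyldimethylsilyl)oxy]-2-formyl-1,3-dimethylcyclohex-4-ene-1-carboxylate
Conditions: diphenylprolinol-derived B-(o-tolyl)oxazaborolidine·HNTf2 (20 mol %, using the enantiomer that gives 7), CH2Cl2, −78 °C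
Reagents that add atoms: none
Why: Catalytic enantioselective Diels–Alder reaction: the Lewis acid binds the formyl group, so the nucleophilic CH2 terminus of 6 bonds to the carbon β to CHO (C4) and the methyl-bearing terminus to C5, both directing effects of the diene agreeing. Suprafacial addition turns the (E)-geometry of 4 into CHO trans to CO2Me (cis to the C4 methyl), which is the C4/C5 relationship of the target; the catalyst selects the face and so the absolute configuration, and the endo-derived methyl centre (future C10) is transient.

Step 5
Reactants: 7 methyl (1S,2S,3S)-5-[(tert-butyldimethylsilyl)oxy]-2-formyl-1,3-dimethylcyclohex-4-ene-1-carboxylate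
Product: 8 methyl (1S,2S,3R)-5-[(tert-butyldimethylsilyl)oxy]-2-ethenyl-1,3-dimethylcyclohex-4-ene-1-carboxylate
Conditions: Ph3PCH3Br, KN(SiMe3)2, THF, −78 → 0 °C
Reagents that add atoms: methyltriphenylphosphonium bromide (used as its ylide) C[P+](c1ccccc1)(c1ccccc1)c1ccccc1.[Br-]
Why: Wittig methylenation; addition of the unhindered aldehyde to the salt-free ylide at low temperature should outrun enolisation, so the epimerisable C5 centre is kept, and the ester and silyl enol ether are inert.

Step 6
Reactants: 9 (3S)-3,7-dimethyloct-6-en-1-ol
Product: 10 (3S)-3,7-dimethyloct-6-en-1-yl acetate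
Conditions: Ac2O, pyridine, DMAP (cat.), CH2Cl2, rt
Reagents that add atoms: acetic anhydride CC(=O)OC(C)=O
Why: Nucleophile-catalysed acylation of the primary alcohol; this installs the C15 acetate of the target at the outset, and C13 is not involved.

Step 7
Reactants: 10 (3S)-3,7-dimethyloct-6-en-1-yl acetate
Product: 12 (3S)-3-methyl-6-oxohexyl acetate, via ozonide 11 (not isolated)
Conditions: O3, CH2Cl2, −78 °C; then Me2S, −78 °C → rt
Reagents that add atoms: ozone [O-][O+]=O
Why: Ozonolysis with reductive work-up cleaves the only alkene; the aldehyde carbon is the future C9, and the acetate and C13 are untouched.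

Step 8
Reactants: 12 (3S)-3-methyl-6-oxohexyl acetate
Product: 13 (3S)-7,7-dibromo-3-methylhept-6-en-1-yl acetate
Conditions: CBr4, PPh3, CH2Cl2, 0 °C
Reagents that add atoms: carbon tetrabromide BrC(Br)(Br)Br
Why: Ramirez gem-dibromo-olefination (Wittig reaction of the ylide Ph3P=CBr2); it adds C8 and gives two bromides that differ sterically, which the next step uses.

Step 9
Reactants: 8 methyl (1S,2S,3R)-5-[(tert-butyldimethylsilyl)oxy]-2-ethenyl-1,3-dimethylcyclohex-4-ene-1-carboxylate; 13 (3S)-7,7-dibromo-3-methylhept-6-en-1-yl acetate
Product: 15 methyl (1S,2S,3R)-2-[(3Z,7S)-9-(acetyloxy)-3-bromo-7-methylnon-3-en-1-yl]-5-[(tert-butyldimethylsilyl)oxy]-1,3-dimethylcyclohex-4-ene-1-carboxylate, via alkylborane 14 (not isolated)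
Conditions: 9-BBN, THF, 0 °C → rt; then 13, Pd2(dba)3 (2.5 mol %), P(2-furyl)3 (15 mol %), aq. K3PO4, THF/DMF, rt → 40 °C
Reagents that add atoms: none
Why: Anti-Markovnikov hydroboration of the terminal vinyl group (the trisubstituted silyl enol ether is much slower) followed by B-alkyl Suzuki–Miyaura coupling. Zerovalent palladium inserts first into the less hindered C–Br bond trans to the chain, so C7 enters trans to C11 and the remaining bromide is cis, giving the (Z)-bromoalkene.

Step 10
Reactants: 15 methyl (1S,2S,3R)-2-[(3Z,7S)-9-(acetyloxy)-3-bromo-7-methylnon-3-en-1-yl]-5-[(tert-butyldimethylsilyl)oxy]-1,3-dimethylcyclohex-4-ene-1-carboxylate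
Product: 16 methyl (1S,2S)-2-[(3Z,7S)-9-(acetyloxy)-3-bromo-7-methylnon-3-en-1-yl]-1,3-dimethyl-5-oxocyclohex-3-ene-1-carboxylate
Conditions: Pd(OAc)2 (1.1 equiv), MeCN, rt → 40 °C
Reagents that add atoms: none
Why: Saegusa–Ito oxidation: divalent palladium adds to C1 of the silyl enol ether and β-hydride elimination can only take H-10, giving the C1=C10 enone regiospecifically and erasing the transient C10 centre; the neutral conditions should leave the γ-stereocentre C5 alone.

Step 11
Reactants: 16 methyl (1S,2S)-2-[(3Z,7S)-9-(acetyloxy)-3-bromo-7-methylnon-3-en-1-yl]-1,3-dimethyl-5-oxocyclohex-3-ene-1-carboxylate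
Product: 17 methyl (1S,2S)-2-{(3Z,7S)-9-(acetyloxy)-7-methyl-3-[(trimethylsilyl)methyl]non-3-en-1-yl}-1,3-dimethyl-5-oxocyclohex-3-ene-1-carboxylate
Conditions: Me3SiCH2MgCl, ZnCl2, THF, 0 °C; then 16, Pd[P(t-Bu)3]2 (5 mol %), THF, rt
Reagents that add atoms: (trimethylsilyl)methylmagnesium chloride (transmetalated to zinc) C[Si](C)(C)C[Mg]Cl
Why: Negishi coupling of the alkenyl bromide; with the bulky trialkylphosphine the substitution should proceed with retention, so the silylmethyl group ends cis to C11 ((Z)-allylsilane), and the organozinc tolerates enone, ester and acetate.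

Step 12
Reactants: 17 methyl (1S,2S)-2-{(3Z,7S)-9-(acetyloxy)-7-methyl-3-[(trimethylsilyl)methyl]non-3-en-1-yl}-1,3-dimethyl-5-oxocyclohex-3-ene-1-carboxylate
Product: 19 methyl (1S,4aR,5S,8aS)-5-[(3S)-5-(acetyloxy)-3-methylpentyl]-1,4a-dimethyl-6-methylidene-3-oxodecahydronaphthalene-1-carboxylate, via titanium enolate 18 (not isolated)
Conditions: TiCl4 (2.5 equiv), CH2Cl2, −78 °C; aq. NaHCO3
Reagents that add atoms: none
Why: Intramolecular Hosomi–Sakurai conjugate addition (SE2′ attack of an allylsilane on a Lewis-acid-activated enone): TiCl4 binds the C2 carbonyl, the γ-carbon C9 bonds to C10, the β-silyl cation at C8 loses Me3Si from C17 to give the C8=C17 methylene without regiochemical ambiguity, and work-up protonates titanium enolate 18 at C1. The closest known reaction type is the Lewis-acid cyclisation of 3-methylcyclohex-2-enones carrying an allylsilane chain on C4 to cis-fused methylenedecalones. Ring B closes 6-exo-trig with respect to the C1=C10 acceptor (6-endo with respect to the C8=C9 donor). C10 is controlled by C5: the three-atom tether C6–C7–C8 can deliver C9 only to the face of C10 on which C6 sits, and overlap with the enone π* needs an axial trajectory, so C9–C10 forms cis to C5–C6 and C20 ends cis to H-5 (cis fusion). C9 is controlled by the alkene geometry: in the chair-like forming ring the C9 substituent trans to C7 becomes equatorial, so the (Z)-silane puts C11 equatorial and cis to C20, while the axial alternative would clash 1,3-diaxially with C4. The step needs 1,4- over 1,2-addition (only C10 is within reach through a six-membered transition state), γ-attack of the silane (secured by silicon) and cyclisation faster than protodesilylation (aprotic, low temperature).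

Step 13
Reactants: 19 methyl (1S,4aR,5S,8aS)-5-[(3S)-5-(acetyloxy)-3-methylpentyl]-1,4a-dimethyl-6-methylidene-3-oxodecahydronaphthalene-1-carboxylate
Product: 20 methyl (1S,4aR,5S,8aS)-5-[(3S)-5-(acetyloxy)-3-methylpentyl]-1,4a-dimethyl-6-methylidene-3-[2-(4-methylbenzenesulfonyl)hydrazinylidene]decahydronaphthalene-1-carboxylate
Conditions: TsNHNH2, EtOH, 60 °C
Reagents that add atoms: 4-methylbenzenesulfonohydrazide Cc1ccc(cc1)S(=O)(=O)NN
Why: Condensation of the only ketone (flanked by two CH2 groups) to the tosylhydrazone; the esters and the exocyclic alkene do not react.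

Step 14
Reactants: 20 methyl (1S,4aR,5S,8aS)-5-[(3S)-5-(acetyloxy)-3-methylpentyl]-1,4a-dimethyl-6-methylidene-3-[2-(4-methylbenzenesulfonyl)hydrazinylidene]decahydronaphthalene-1-carboxylate
Product: 21 methyl (1S,4aR,5S,8aS)-5-[(3S)-5-(acetyloxy)-3-methylpentyl]-1,4a-dimethyl-6-methylidenedecahydronaphthalene-1-carboxylate
Conditions: catecholborane, CHCl3, 0 °C; then NaOAc·3H2O, reflux
Reagents that add atoms: none
Why: Caglioti-type reduction of the tosylhydrazone: hydride adds to C=N, acetate triggers loss of sulfinate, and the diazene loses N2 to leave the C2 methylene. The conditions are non-acidic and non-hydrogenating, so the 8(17)-alkene should neither migrate nor be reduced, and no stereocentre is touched.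

## Compound list

1 | 2,2-dimethoxyacetaldehyde | COC(OC)C=O | starting material
2 | methyl 2-(triphenyl-λ5-phosphanylidene)propanoate | COC(=O)C(C)=P(c1ccccc1)(c1ccccc1)c1ccccc1 | starting material
3 | methyl (2E)-4,4-dimethoxy-2-methylbut-2-enoate | COC(OC)/C=C(\C)C(=O)OC | intermediate
4 | methyl (2E)-2-methyl-4-oxobut-2-enoate | O=C/C=C(\C)C(=O)OC | intermediate
5 | (3E)-pent-3-en-2-one | C/C=C/C(C)=O | starting material
6 | tert-butyl(dimethyl){[(3E)-penta-1,3-dien-2-yl]oxy}silane | C/C=C/C(=C)O[Si](C)(C)C(C)(C)C | intermediate
7 | methyl (1S,2S,3S)-5-[(tert-butyldimethylsilyl)oxy]-2-formyl-1,3-dimethylcyclohex-4-ene-1-carboxylate | O=C[C@H]1[C@@H](C)C=C(O[Si](C)(C)C(C)(C)C)C[C@]1(C)C(=O)OC | intermediate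
8 | methyl (1S,2S,3R)-5-[(tert-butyldimethylsilyl)oxy]-2-ethenyl-1,3-dimethylcyclohex-4-ene-1-carboxylate | C=C[C@H]1[C@@H](C)C=C(O[Si](C)(C)C(C)(C)C)C[C@]1(C)C(=O)OC | intermediate
9 | (3S)-3,7-dimethyloct-6-en-1-ol ((S)-citronellol) | CC(C)=CCC[C@H](C)CCO | starting material
10 | (3S)-3,7-dimethyloct-6-en-1-yl acetate | CC(C)=CCC[C@H](C)CCOC(C)=O | intermediate
11 | (3S)-5-(5,5-dimethyl-1,2,4-trioxolan-3-yl)-3-methylpentyl acetate (ozonide, both epimers at the ring CH) | CC1(C)OOC(CC[C@H](C)CCOC(C)=O)O1 | intermediate (not isolated)
12 | (3S)-3-methyl-6-oxohexyl acetate | O=CCC[C@H](C)CCOC(C)=O | intermediate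
13 | (3S)-7,7-dibromo-3-methylhept-6-en-1-yl acetate | BrC(Br)=CCC[C@H](C)CCOC(C)=O | intermediate
14 | methyl (1S,2S,3R)-2-[2-(9-borabicyclo[3.3.1]nonan-9-yl)ethyl]-5-[(tert-butyldimethylsilyl)oxy]-1,3-dimethylcyclohex-4-ene-1-carboxylate | C1CC2CCCC(C1)B2CC[C@H]1[C@@H](C)C=C(O[Si](C)(C)C(C)(C)C)C[C@]1(C)C(=O)OC | intermediate (not isolated)
15 | methyl (1S,2S,3R)-2-[(3Z,7S)-9-(acetyloxy)-3-bromo-7-methylnon-3-en-1-yl]-5-[(tert-butyldimethylsilyl)oxy]-1,3-dimethylcyclohex-4-ene-1-carboxylate | Br/C(CC[C@H]1[C@@H](C)C=C(O[Si](C)(C)C(C)(C)C)C[C@]1(C)C(=O)OC)=C\CC[C@H](C)CCOC(C)=O | intermediate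
16 | methyl (1S,2S)-2-[(3Z,7S)-9-(acetyloxy)-3-bromo-7-methylnon-3-en-1-yl]-1,3-dimethyl-5-oxocyclohex-3-ene-1-carboxylate | Br/C(CC[C@H]1C(C)=CC(=O)C[C@]1(C)C(=O)OC)=C\CC[C@H](C)CCOC(C)=O | intermediate
17 | methyl (1S,2S)-2-{(3Z,7S)-9-(acetyloxy)-7-methyl-3-[(trimethylsilyl)methyl]non-3-en-1-yl}-1,3-dimethyl-5-oxocyclohex-3-ene-1-carboxylate | C[Si](C)(C)C/C(CC[C@H]1C(C)=CC(=O)C[C@]1(C)C(=O)OC)=C\CC[C@H](C)CCOC(C)=O | intermediate
18 | methyl (1S,4aR,5S,8aS)-5-[(3S)-5-(acetyloxy)-3-methylpentyl]-1,4a-dimethyl-6-methylidene-3-[(trichlorotitanio)oxy]-1,2,4a,5,6,7,8,8a-octahydronaphthalene-1-carboxylate (titanium enolate) | C=C1CC[C@H]2[C@](C)(C=C(O[Ti](Cl)(Cl)Cl)C[C@]2(C)C(=O)OC)[C@H]1CC[C@H](C)CCOC(C)=O | intermediate (not isolated)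
19 | methyl (1S,4aR,5S,8aS)-5-[(3S)-5-(acetyloxy)-3-methylpentyl]-1,4a-dimethyl-6-methylidene-3-oxodecahydronaphthalene-1-carboxylate | C=C1CC[C@H]2[C@](C)(CC(=O)C[C@]2(C)C(=O)OC)[C@H]1CC[C@H](C)CCOC(C)=O | intermediate
20 | methyl (1S,4aR,5S,8aS)-5-[(3S)-5-(acetyloxy)-3-methylpentyl]-1,4a-dimethyl-6-methylidene-3-[2-(4-methylbenzenesulfonyl)hydrazinylidene]decahydronaphthalene-1-carboxylate | C=C1CC[C@H]2[C@](C)(CC(=NNS(=O)(=O)c3ccc(C)cc3)C[C@]2(C)C(=O)OC)[C@H]1CC[C@H](C)CCOC(C)=O | intermediate
21 | methyl (1S,4aR,5S,8aS)-5-[(3S)-5-(acetyloxy)-3-methylpentyl]-1,4a-dimethyl-6-methylidenedecahydronaphthalene-1-carboxylate (CNP0332643.1) | C=C1CC[C@H]2[C@](C)(CCC[C@]2(C)C(=O)OC)[C@H]1CC[C@H](C)CCOC(C)=O | target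

## Step count and least certain steps

Total step count: 14. Longest linear sequence: 10 steps (1, 2, 4, 5, 9, 10, 11, 12, 13, 14); steps 3 and 6–8 are side branches.

Step 12 (key step). The most likely failure is slow ring closure. The axial approach of C9 to C10 passes over the C4 methyl (C18) in a 1,3-diaxial relationship, much as in additions to a 5,5-disubstituted cyclohexenone, so protodesilylation of the allylsilane by adventitious HCl could outrun cyclisation. A lesser risk is erosion of the C9 ratio through a boat-like closure. The fallback sets out from 16 and returns at 19. A Negishi coupling of 16 with MeZnCl (Pd[P(t-Bu)3]2) should give the methyl-substituted enone F1, the (E)-trisubstituted olefin without silicon. MeAlCl2 in CH2Cl2 at −78 °C should then induce a cation–olefin (conjugate ene-type) closure of the same C9–C10 bond through the same chair, a known reaction type for ω-alkenyl enones. Loss of a C17 proton from the C8 cation gives 19, which would have to be separated from endocyclic alkene isomers; this loss of regiocontrol is why silicon is preferred.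

Step 4. Two things may go wrong: insufficient facial discrimination by the catalyst on a β,β-disubstituted enal (low enantiomeric purity, which the remote C13 centre would turn into inseparable diastereomers later), and acid-induced loss of the silyl dienol ether before cycloaddition. The fallback sets out from 4 and 6 and returns at 7. A Me2AlCl-promoted cycloaddition (CH2Cl2, −78 °C) should give 7 together with its mirror image ent-7 F2. Condensation of the mixture with (1R,2R)-N,N′-dimethyl-1,2-diphenylethane-1,2-diamine gives two diastereomeric imidazolidines. The imidazolidine aminal of 7 F3 is separated by chromatography or crystallisation and hydrolysed on wet silica with a trace of AcOH to return 7 as a single enantiomer.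

Step 9. The risk is incomplete discrimination between the two C–Br bonds of 13 (double coupling or coupling at the cis bromide, giving the wrong alkene geometry), together with slow transmetalation of the hindered B-alkyl group. The fallback sets out from 8 and returns at 15. Hydroboration of 8 and oxidation with NaBO3·4H2O should give primary alcohol F4. An Appel reaction (I2, PPh3, imidazole) gives primary iodide F5, and zinc insertion (Zn dust, THF) gives alkylzinc iodide F6. F6 is coupled with 13 under PdCl2(DPEphos) catalysis, a Negishi monoalkylation known to be highly trans-selective on 1,1-dibromoalkenes.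

Step 10. The risk is sluggish palladation of the robust tert-butyldimethylsilyl enol ether, which would let zerovalent palladium accumulate and insert into the alkenyl bromide; epimerisation of C5 through the dienol is a further risk if the medium turns acidic. The fallback sets out from 15 and returns at 16. Desilylation with Bu4NF/AcOH (THF, 0 °C) should give saturated ketone F7. Dehydrogenation with 2-iodoxybenzoic acid (IBX, DMSO/toluene, 65 °C) can only introduce the C1=C10 double bond, because C4 is quaternary, and gives 16 without any palladium.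

## Further compounds

F1 | step 12 | methyl (1S,2S)-2-[(3E,7S)-9-(acetyloxy)-3,7-dimethylnon-3-en-1-yl]-1,3-dimethyl-5-oxocyclohex-3-ene-1-carboxylate | C/C(CC[C@H]1C(C)=CC(=O)C[C@]1(C)C(=O)OC)=C\CC[C@H](C)CCOC(C)=O
F2 | step 4 | methyl (1R,2R,3R)-5-[(tert-butyldimethylsilyl)oxy]-2-formyl-1,3-dimethylcyclohex-4-ene-1-carboxylate (ent-7) | O=C[C@@H]1[C@H](C)C=C(O[Si](C)(C)C(C)(C)C)C[C@@]1(C)C(=O)OC
F3 | step 4 | methyl (1S,2S,3R)-5-[(tert-butyldimethylsilyl)oxy]-2-[(4R,5R)-1,3-dimethyl-4,5-diphenylimidazolidin-2-yl]-1,3-dimethylcyclohex-4-ene-1-carboxylate | CN1C([C@H]2[C@@H](C)C=C(O[Si](C)(C)C(C)(C)C)C[C@]2(C)C(=O)OC)N(C)[C@H](c2ccccc2)[C@H]1c1ccccc1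
F4 | step 9 | methyl (1S,2S,3R)-5-[(tert-butyldimethylsilyl)oxy]-2-(2-hydroxyethyl)-1,3-dimethylcyclohex-4-ene-1-carboxylate | OCC[C@H]1[C@@H](C)C=C(O[Si](C)(C)C(C)(C)C)C[C@]1(C)C(=O)OC
F5 | step 9 | methyl (1S,2S,3R)-5-[(tert-butyldimethylsilyl)oxy]-2-(2-iodoethyl)-1,3-dimethylcyclohex-4-ene-1-carboxylate | ICC[C@H]1[C@@H](C)C=C(O[Si](C)(C)C(C)(C)C)C[C@]1(C)C(=O)OC
F6 | step 9 | {2-[(1S,2S,6R)-4-[(tert-butyldimethylsilyl)oxy]-2-(methoxycarbonyl)-2,6-dimethylcyclohex-3-en-1-yl]ethyl}zinc iodide | I[Zn]CC[C@H]1[C@@H](C)C=C(O[Si](C)(C)C(C)(C)C)C[C@]1(C)C(=O)OC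
F7 | step 10 | methyl (1S,2S,3S)-2-[(3Z,7S)-9-(acetyloxy)-3-bromo-7-methylnon-3-en-1-yl]-1,3-dimethyl-5-oxocyclohexane-1-carboxylate | Br/C(CC[C@H]1[C@@H](C)CC(=O)C[C@]1(C)C(=O)OC)=C\CC[C@H](C)CCOC(C)=O
A1 | alternative 1 | methyl (6E,10E,14S)-16-(acetyloxy)-2,6,10,14-tetramethyl-3-oxohexadeca-6,10-dienoate | COC(=O)C(C)C(=O)CC/C(C)=C/CC/C(C)=C/CC[C@H](C)CCOC(C)=O
A2 | alternative 1 | methyl (1R,4aR,5S,8aR)-5-[(3S)-5-(acetyloxy)-3-methylpentyl]-1,4a-dimethyl-6-methylidene-2-oxodecahydronaphthalene-1-carboxylate (trans-fused) | C=C1CC[C@@H]2[C@](C)(CCC(=O)[C@]2(C)C(=O)OC)[C@H]1CC[C@H](C)CCOC(C)=O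
A3 | alternative 2 | methyl (1R,4aS)-1,4a-dimethyl-2,5-dioxo-1,2,3,4,4a,5,6,7-octahydronaphthalene-1-carboxylate | COC(=O)[C@@]1(C)C(=O)CC[C@]2(C)C(=O)CCC=C12
A4 | alternative 3 | methyl 2-methyl-3-oxopent-4-enoate | COC(=O)C(C)C(=O)C=C
A5 | alternative 3 | methyl (1R,4aS,8aS)-1,4a-dimethyl-2,5-dioxodecahydronaphthalene-1-carboxylate (cis-fused) | COC(=O)[C@@]1(C)C(=O)CC[C@]2(C)C(=O)CCC[C@H]12
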